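**Plan**

- Retrosynthesis (target numbering; ring A = the trimethoxybenzo ring, ring B = C1, C2, C3, C4, C4a, C8a): both CH2OH groups go back to methyl esters; the C1–C2 bond is then cut to a diazo ester (carbene) at C2 and the C1 methylene of a diarylmethane; last come C3=C4 (Stobbe) and the ring A–C1 bond (Suzuki).
- Forward: diarylmethane aldehyde, E-arylidenesuccinate, diazo transfer at C2, ring B closed by Rh-carbene insertion into C1–H, equilibration at C2, reduction of both esters.
- Enabling feature: the C1–H bond is doubly benzylic between the 3,4-dimethoxyphenyl ring and ring A (OMe ortho at C8 and para at C6 to C8a), hence strongly hydridic. Ring A (C8a, C4a) and the E C3=C4 bond hold it 1,6 to C2, so the atoms from the carbene carbon to this C–H are exactly ring B.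
- Stereochemistry: C1 from catalyst-controlled choice between the two enantiotopic C1–H bonds; C2 from thermodynamic equilibration of the ester to trans relative to the fixed C1.

Key step: step 6

Assumption: the sense of induction of Rh2(S-PTAD)4 at C1 of this new substrate cannot be taken from precedent; the S catalyst is written, and Rh2(R-PTAD)4 would be used instead if a first run showed the (1S) series.

**Step 1**
Reactants: 1 3,4-dimethoxybenzyl chloride
Product: 2 2-(3,4-dimethoxybenzyl)-4,4,5,5-tetramethyl-1,3,2-dioxaborolane
Conditions: B2pin2 (1.1 equiv), Pd(dba)2 (3 mol %), P(4-MeOC6H4)3 (6 mol %), KOAc (1.5 equiv), toluene, 50 °C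
Reagents that add atoms: bis(pinacolato)diboron, CC1(C)OB(OC1(C)C)B1OC(C)(C)C(C)(C)O1
Why: Miyaura borylation of a benzylic chloride (oxidative addition, acetate-assisted transmetalation with the diboron, reductive elimination) should give the benzylboronate; no stereocentre is formed.

**Step 2**
Reactants: 2 2-(3,4-dimethoxybenzyl)-4,4,5,5-tetramethyl-1,3,2-dioxaborolane; 3 2-bromo-3,4,5-trimethoxybenzaldehyde
Product: 4 2-(3,4-dimethoxybenzyl)-3,4,5-trimethoxybenzaldehyde
Conditions: Pd(OAc)2 (5 mol %), SPhos (10 mol %), K3PO4 (3 equiv), toluene/H2O 10:1, 90 °C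
Reagents that add atoms: none
Why: sp2–sp3 Suzuki–Miyaura coupling, in which the dialkylbiarylphosphine should allow oxidative addition into the di-ortho-substituted, formyl-activated bromide and transmetalation of the benzylboronate while the aldehyde is inert to the boron reagent; no stereocentre is formed.

**Step 3**
Reactants: 4 2-(3,4-dimethoxybenzyl)-3,4,5-trimethoxybenzaldehyde; 5 dimethyl succinate
Product: 6 (E)-4-[2-(3,4-dimethoxybenzyl)-3,4,5-trimethoxyphenyl]-3-(methoxycarbonyl)but-3-enoic acid
Conditions: NaOMe (2.5 equiv), MeOH, reflux; then 1 M HCl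
Reagents that add atoms: none
Why: Stobbe condensation (aldol addition, lactonisation to the paraconic ester, E1cB opening) should give the half-ester with the free acid on the CH2 branch and the E alkene, in which ring A is trans to the conjugated ester and therefore cis to the CH2 carbon that becomes C2.

**Step 4**
Reactants: 6 (E)-4-[2-(3,4-dimethoxybenzyl)-3,4,5-trimethoxyphenyl]-3-(methoxycarbonyl)but-3-enoic acid
Product: 7 dimethyl (E)-2-[[2-(3,4-dimethoxybenzyl)-3,4,5-trimethoxyphenyl]methylidene]butanedioate
Conditions: MeI (1.5 equiv), K2CO3 (1.5 equiv), DMF, rt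
Reagents that add atoms: iodomethane, CI
Why: SN2 O-alkylation of the carboxylate under a mild carbonate base should give the diester without moving the double bond or changing its geometry.

**Step 5**
Reactants: 7 dimethyl (E)-2-[[2-(3,4-dimethoxybenzyl)-3,4,5-trimethoxyphenyl]methylidene]butanedioate
Product: 8 dimethyl (E)-2-diazo-3-[[2-(3,4-dimethoxybenzyl)-3,4,5-trimethoxyphenyl]methylidene]butanedioate (ring A cis to the diazo carbon)
Conditions: p-ABSA (1.3 equiv), DBU (1.5 equiv), MeCN, 0 °C, dark; short silica plug, used at once
Reagents that add atoms: 4-acetamidobenzenesulfonyl azide, CC(=O)Nc1ccc(cc1)S(=O)(=O)N=[N+]=[N-]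
Why: Regitz diazo transfer to the only acidic position (the CH2 alpha to the ester and allylic to the aryl acrylate), as in the preparation of vinyldiazoacetates from β,γ-unsaturated esters, should give the vinyl diazo ester with the C3=C4 geometry retained because that bond stays a double bond in the dienolate.

**Step 6**
Reactants: 8 dimethyl (E)-2-diazo-3-[[2-(3,4-dimethoxybenzyl)-3,4,5-trimethoxyphenyl]methylidene]butanedioate
Product: 9 dimethyl (1R,2R)-1-(3,4-dimethoxyphenyl)-6,7,8-trimethoxy-1,2-dihydronaphthalene-2,3-dicarboxylate (cis: C1 aryl and C2 ester on the same face)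
Conditions: Rh2(S-PTAD)4 (1 mol %), CH2Cl2, -40 °C to 0 °C, slow addition of 8 over 2 h, Ar
Reagents that add atoms: none
Why: Proposed new method: loss of N2 gives a Rh(II)-bound donor/acceptor vinylcarbene at C2, and because the E alkene places ring A cis to C2, the C1 methylene ortho to the alkenyl group lies about 3 Å from the carbene carbon, so its doubly benzylic C–H bond, made hydridic by the para-methoxy group of the 3,4-dimethoxyphenyl ring and the ortho- and para-methoxy groups of ring A, should undergo the usual three-centre hydride-transfer/C–C bond-forming insertion. The closest known reactions are the Rh2(PTTL)4- and Rh2(PTAD)4-catalysed enantioselective intramolecular insertions of aryldiazoacetates into benzylic C–H bonds (cis-2-aryl-2,3-dihydrobenzofuran-3-carboxylates) and the intermolecular benzylic C–H insertions of vinyldiazoacetates; new here are the vinyl donor tied through a cis-styrene unit to a diarylmethane C–H and the six-membered ring. Ring B is closed by a 1,6-C–H insertion, formally a 6-endo closure because the C3=C4 bond lies inside the new ring. C1 is set by the chiral carboxylate pocket, which selects one of the two enantiotopic C1–H bonds; C2 is set in the same transition state and is expected cis to the C1 aryl (aryl turned away from rhodium, as in the dihydrobenzofuran precedent), which is harmless because C2 is corrected in step 7. The step needs insertion into C1–H rather than attack of the carbene on the free ortho carbon C5 of ring A (Nazarov-type closure to an indene) or loss of the metal after hydride transfer (free o-quinodimethane, racemic 6π closure); in the substrate this rests on the E geometry that points the C1 methylene at the carbene, on the two donor-substituted rings that make C1–H exceptionally hydridic, and on the unstrained six-membered ring that lets C–C bond formation keep pace with hydride transfer.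

**Step 7**
Reactants: 9 dimethyl (1R,2R)-1-(3,4-dimethoxyphenyl)-6,7,8-trimethoxy-1,2-dihydronaphthalene-2,3-dicarboxylate
Product: 10 dimethyl (1R,2S)-1-(3,4-dimethoxyphenyl)-6,7,8-trimethoxy-1,2-dihydronaphthalene-2,3-dicarboxylate (trans)
Conditions: NaOMe (0.2 equiv), MeOH/THF 1:1, 0 °C to rt, Ar; AcOH quench
Reagents that add atoms: none
Why: base-mediated epimerisation of the ester α-stereocentre through the dienolate, as in the cis-to-trans equilibration of 2-aryl-2,3-dihydrobenzofuran-3-carboxylates, should favour trans because the peri 8-methoxy group holds the C1 aryl pseudo-axial and only the trans isomer lets the C2 ester also be pseudo-axial, away from the C3 ester; C1 is not acidic and is untouched.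

**Step 8**
Reactants: 10 dimethyl (1R,2S)-1-(3,4-dimethoxyphenyl)-6,7,8-trimethoxy-1,2-dihydronaphthalene-2,3-dicarboxylate
Product: 11 [(1R,2S)-1-(3,4-dimethoxyphenyl)-6,7,8-trimethoxy-1,2-dihydronaphthalene-2,3-diyl]dimethanol (CNP0274357.1)
Conditions: DIBAL-H (6 equiv), CH2Cl2, -78 °C to 0 °C; aq. Rochelle salt
Reagents that add atoms: none
Why: DIBAL-H 1,2-reduction of the saturated and the conjugated ester to the primary alcohols should leave the styrene double bond intact, and the Lewis-acidic, non-basic hydride at low temperature should not epimerise C2.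

**Compound list**

1 | 3,4-dimethoxybenzyl chloride | COc1ccc(CCl)cc1OC | starting material
2 | 2-(3,4-dimethoxybenzyl)-4,4,5,5-tetramethyl-1,3,2-dioxaborolane | COc1ccc(CB2OC(C)(C)C(C)(C)O2)cc1OC | intermediate
3 | 2-bromo-3,4,5-trimethoxybenzaldehyde | COc1cc(C=O)c(Br)c(OC)c1OC | starting material
4 | 2-(3,4-dimethoxybenzyl)-3,4,5-trimethoxybenzaldehyde | COc1cc(C=O)c(Cc2ccc(OC)c(OC)c2)c(OC)c1OC | intermediate
5 | dimethyl succinate | COC(=O)CCC(=O)OC | starting material
6 | (E)-4-[2-(3,4-dimethoxybenzyl)-3,4,5-trimethoxyphenyl]-3-(methoxycarbonyl)but-3-enoic acid | OC(=O)C/C(C(=O)OC)=C\c1cc(OC)c(OC)c(OC)c1Cc1ccc(OC)c(OC)c1 | intermediate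
7 | dimethyl (E)-2-[[2-(3,4-dimethoxybenzyl)-3,4,5-trimethoxyphenyl]methylidene]butanedioate | COC(=O)C/C(C(=O)OC)=C\c1cc(OC)c(OC)c(OC)c1Cc1ccc(OC)c(OC)c1 | intermediate
8 | dimethyl (E)-2-diazo-3-[[2-(3,4-dimethoxybenzyl)-3,4,5-trimethoxyphenyl]methylidene]butanedioate | COC(=O)C(=[N+]=[N-])/C(C(=O)OC)=C\c1cc(OC)c(OC)c(OC)c1Cc1ccc(OC)c(OC)c1 | intermediate
9 | dimethyl (1R,2R)-1-(3,4-dimethoxyphenyl)-6,7,8-trimethoxy-1,2-dihydronaphthalene-2,3-dicarboxylate (cis) | COc1ccc([C@@H]2c3c(cc(OC)c(OC)c3OC)C=C(C(=O)OC)[C@@H]2C(=O)OC)cc1OC | intermediate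
10 | dimethyl (1R,2S)-1-(3,4-dimethoxyphenyl)-6,7,8-trimethoxy-1,2-dihydronaphthalene-2,3-dicarboxylate (trans) | COc1ccc([C@@H]2c3c(cc(OC)c(OC)c3OC)C=C(C(=O)OC)[C@H]2C(=O)OC)cc1OC | intermediate
11 | [(1R,2S)-1-(3,4-dimethoxyphenyl)-6,7,8-trimethoxy-1,2-dihydronaphthalene-2,3-diyl]dimethanol | COc1ccc([C@@H]2c3c(cc(OC)c(OC)c3OC)C=C(CO)[C@H]2CO)cc1OC | target

**Step count and risks**

Total step count: 8. Longest linear sequence: 8 steps (1 to 11).

Steps most likely to fail:

Step 6 (Proposed new method). The vinylcarbene may close onto the electron-rich free ortho carbon C5 of ring A (indene formation) instead of inserting into C1–H. The metal may also leave after hydride transfer, so that a free o-quinodimethane closes without catalyst control and the enantiomeric purity is eroded. The fallback sets out from 8 and replaces the two-electron rhodium carbene by cobalt(II)-porphyrin metalloradical catalysis ([Co(TPP)] 5 mol %, toluene, 60 °C). The cobalt(III)–carbene radical should abstract a hydrogen atom from C1–H (a radical step that does not attack ring A), and the resulting o-quinodimethane should close by thermal 6π electrocyclisation; this is the same type of sequence known for cobalt carbene radicals in 1,2-dihydronaphthalene synthesis. The product would be the racemic cis diester, that is 9 together with dimethyl (1S,2S)-1-(3,4-dimethoxyphenyl)-6,7,8-trimethoxy-1,2-dihydronaphthalene-2,3-dicarboxylate F1. Equilibration with NaOMe/MeOH as in step 7 would give the racemic trans diester, that is 10 together with dimethyl (1S,2R)-1-(3,4-dimethoxyphenyl)-6,7,8-trimethoxy-1,2-dihydronaphthalene-2,3-dicarboxylate F2. Preparative HPLC on a chiral stationary phase (amylose tris(3,5-dimethylphenylcarbamate)) would separate the two, and the route is rejoined at 10.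

Step 5. Under DBU the dienolate may equilibrate (E/Z scrambling of C3=C4, migration to the arylmethyl-maleate), and the diazo alkene may cyclise to a pyrazole during the exposure to base. The fallback sets out from 7 and activates the methylene before the transfer (detrifluoroacetylative diazo transfer). Kinetic deprotonation (LiHMDS, THF, -78 °C) and acylation with CF3CO2CH2CF3 should give dimethyl (E)-2-[[2-(3,4-dimethoxybenzyl)-3,4,5-trimethoxyphenyl]methylidene]-3-(2,2,2-trifluoroacetyl)butanedioate F3 (racemic at the acylated carbon, largely enolised). With MsN3, Et3N and H2O in MeCN at rt this should pass to 8 within minutes under a weak base; the route is rejoined at 8.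

Step 7. The dienolate may be reprotonated at C4 (migration of the double bond to C2=C3), or it may be oxidised by air to the 1-arylnaphthalene. The fallback sets out from 9 and moves the equilibration to the aldehyde oxidation level. DIBAL-H reduction as in step 8 should give [(1R,2R)-1-(3,4-dimethoxyphenyl)-6,7,8-trimethoxy-1,2-dihydronaphthalene-2,3-diyl]dimethanol F4. Swern oxidation ((COCl)2, DMSO, then Et3N, -78 °C to 0 °C) should give (1R,2R)-1-(3,4-dimethoxyphenyl)-6,7,8-trimethoxy-1,2-dihydronaphthalene-2,3-dicarbaldehyde F5. Its far more acidic C2–H should be equilibrated by the triethylamine of the same operation to (1R,2S)-1-(3,4-dimethoxyphenyl)-6,7,8-trimethoxy-1,2-dihydronaphthalene-2,3-dicarbaldehyde F6. Luche reduction (NaBH4, CeCl3·7H2O, MeOH, -20 °C) would then give the target; the route is rejoined at 11.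

**Further compounds**

F1 | step 6 | dimethyl (1S,2S)-1-(3,4-dimethoxyphenyl)-6,7,8-trimethoxy-1,2-dihydronaphthalene-2,3-dicarboxylate (enantiomer of 9) | COc1ccc([C@H]2c3c(cc(OC)c(OC)c3OC)C=C(C(=O)OC)[C@H]2C(=O)OC)cc1OC
F2 | step 6 | dimethyl (1S,2R)-1-(3,4-dimethoxyphenyl)-6,7,8-trimethoxy-1,2-dihydronaphthalene-2,3-dicarboxylate (enantiomer of 10) | COc1ccc([C@H]2c3c(cc(OC)c(OC)c3OC)C=C(C(=O)OC)[C@@H]2C(=O)OC)cc1OC
F3 | step 5 | dimethyl (E)-2-[[2-(3,4-dimethoxybenzyl)-3,4,5-trimethoxyphenyl]methylidene]-3-(2,2,2-trifluoroacetyl)butanedioate | COC(=O)C(C(=O)C(F)(F)F)/C(C(=O)OC)=C\c1cc(OC)c(OC)c(OC)c1Cc1ccc(OC)c(OC)c1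
F4 | step 7 | [(1R,2R)-1-(3,4-dimethoxyphenyl)-6,7,8-trimethoxy-1,2-dihydronaphthalene-2,3-diyl]dimethanol | COc1ccc([C@@H]2c3c(cc(OC)c(OC)c3OC)C=C(CO)[C@@H]2CO)cc1OC
F5 | step 7 | (1R,2R)-1-(3,4-dimethoxyphenyl)-6,7,8-trimethoxy-1,2-dihydronaphthalene-2,3-dicarbaldehyde | COc1ccc([C@@H]2c3c(cc(OC)c(OC)c3OC)C=C(C=O)[C@@H]2C=O)cc1OC
F6 | step 7 | (1R,2S)-1-(3,4-dimethoxyphenyl)-6,7,8-trimethoxy-1,2-dihydronaphthalene-2,3-dicarbaldehyde | COc1ccc([C@@H]2c3c(cc(OC)c(OC)c3OC)C=C(C=O)[C@H]2C=O)cc1OC
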